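The route builds the cis-decalin in one enantioselective quinone Diels–Alder step, adds the side chain at C9, and closes the two spiro ethers last.

Everything rests on cutting ring A from ring B at C1–C10 and C4–C5 (labdane numbering). Ring B, with para oxygens at C6 and C9 and methyls at C8 and C10, is 2,6-dimethyl-1,4-benzoquinone in disguise. The cis ring fusion (H5 and the C10 methyl on one face) next to the C4 gem-dimethyl group is the signature of a [4+2] addition of 4-methylpenta-1,3-diene across C5=C10. One catalytic enantioselective Diels–Alder step thus assembles the cis-decalin, quaternary C10, C4 and both ring B oxygens from two bought achiral partners. The side chain is then added at C9, and the spiro ethers are closed by epoxide opening and alkynol cycloisomerisation.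

Key step: step 1

Numbering used below: labdane numbering (decalin C1–C10, gem-dimethyl on C4, oxygen on C6, methyl-bearing C8, spiro C9, angular methyl on C10; side chain C11, C12, spiro C13, enol ether C14=C15, OCH2 = C16). β is the face of the C10 methyl; the target is cis-fused (H5 β).

Assumption: the (R)-catalyst in step 1 is assigned from the accepted binding model for quinones, and D-(−)-diethyl tartrate in step 12 from the empirical face rule for allylic alcohols. Each mirror-image reagent is equally available should an assignment have to be reversed.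

Step 1
Reactants: 1 2,6-dimethyl-1,4-benzoquinone; 2 4-methylpenta-1,3-diene
Product: 3 cis-fused ene-dione (4aR,8aS)-2,5,5,8a-tetramethyl-4a,5,8,8a-tetrahydronaphthalene-1,4-dione
Conditions: (R)-3,3-diphenyl-1-(o-tolyl)tetrahydro-1H,3H-pyrrolo[1,2-c][1,3,2]oxazaborole·HNTf2 (20 mol %), 2 in excess, CH2Cl2, −78 to −40 °C
Reagents that add atoms: none
Why: The N-protonated oxazaborolidine binds the C6 carbonyl of 1, the less hindered and more basic one because it lies between two CH groups, which lowers the LUMO of C5=C10 and makes C10 its electrophilic end; the CH2 terminus of 2 (C1) bonds to C10 slightly ahead of the CMe2 terminus (C4) bonding to C5, with tertiary allylic cation character building up at C4, in a concerted but asynchronous [4+2] cycloaddition. The closest known reaction type is the Lewis-acid- or chiral-oxazaborolidinium-catalysed Diels–Alder addition of 1-substituted butadienes to 2,6-dimethylbenzoquinone, which gives cis-fused angular-methyl ene-diones. Ring A is closed onto the bought ring B by this intermolecular six-membered cycloaddition, suprafacial on both partners. C5 and C10 are created together: their cis relation follows from suprafacial addition to the quinone C=C, and their absolute configuration from the catalyst, which shields one face of the bound dienophile. The step needs regioselectivity (C1 to C10, C4 to C5) and enantioface selectivity, the first secured by catalyst binding at the C6 carbonyl together with the polarised diene; site and endo/exo selectivity do not arise because the two quinone C=C bonds are symmetry-equivalent and neither diene terminus carries a stereogenic substituent. The Z-methyl of 2, which disfavours the s-cis conformer, is the recognised weakness and is countered by the strongly activated quinone and an excess of diene.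

Step 2
Reactants: 3 cis-fused ene-dione
Product: 4 6α-hydroxy enone (4S,4aR,8aS)-4-hydroxy-2,5,5,8a-tetramethyl-4a,5,8,8a-tetrahydronaphthalen-1(4H)-one
Conditions: NaBH4, CeCl3·7H2O, MeOH, −78 °C
Reagents that add atoms: none
Why: Luche 1,2-reduction: cerium-activated borohydride should attack only the C6 carbonyl (between two CH groups) and not the C9 carbonyl wedged between C10 and the C8 methyl, arriving from the convex β face away from ring A, which sets C6 as the 6α-alcohol and removes the carbonyl that made C5 epimerisable.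

Step 3
Reactants: 4 6α-hydroxy enone
Product: 6 6β-hydroxy enone (4R,4aR,8aS)-4-hydroxy-2,5,5,8a-tetramethyl-4a,5,8,8a-tetrahydronaphthalen-1(4H)-one, via 6β-(4-nitrobenzoate) ester 5 (not isolated)
Conditions: 4-O2NC6H4CO2H, PPh3, DIAD, THF, 0 °C to rt; then K2CO3, MeOH, 0 °C
Reagents that add atoms: 4-nitrobenzoic acid, O=C(O)c1ccc(cc1)[N+](=O)[O-]
Why: Mitsunobu inversion followed by methanolysis in the same flask: the allylic 6α-oxyphosphonium ion is displaced by the acidic 4-nitrobenzoate in an SN2 step from the open β face, which inverts C6 to the 6β configuration, and cold carbonate in methanol then frees the hydroxyl before the γ-hydroxy enone can isomerise.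

Step 4
Reactants: 6 6β-hydroxy enone
Product: 7 saturated hydroxy ketone (2R,4R,4aR,8aS)-4-hydroxy-2,5,5,8a-tetramethyloctahydronaphthalen-1(2H)-one (6β-hydroxy-8α-methyl-cis-decalin-9-one)
Conditions: H2 (1 atm), [Ir(cod)(PCy3)(py)]PF6 (5 mol %), CH2Cl2, rt
Reagents that add atoms: none
Why: Hydroxyl-directed homogeneous hydrogenation: the cationic iridium catalyst binds the 6β-hydroxyl and delivers hydrogen to C7=C8 from the β face, which sets C8 with its methyl α, while the unhindered C2=C3 bond of ring A is saturated in the same operation; the product is kept base-free because C8 is next to the ketone.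

Step 5
Reactants: 8 3-bromobut-3-en-1-ol
Product: 9 2-[(3-bromobut-3-en-1-yl)oxy]tetrahydro-2H-pyran
Conditions: 3,4-dihydro-2H-pyran, pyridinium p-toluenesulfonate (cat.), CH2Cl2, rt
Reagents that add atoms: 3,4-dihydro-2H-pyran, C1=COCCC1
Why: Acid-catalysed acetal formation (tetrahydropyranyl ether) masks the hydroxyl proton ahead of the halogen–lithium exchange; no stereocentre of the target is involved.

Step 6
Reactants: 9 2-[(3-bromobut-3-en-1-yl)oxy]tetrahydro-2H-pyran
Product: 11 2-methylidene-4-(tetrahydro-2H-pyran-2-yloxy)butan-1-ol, via vinyllithium 10 (not isolated)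
Conditions: t-BuLi (2 equiv), Et2O, −78 °C; (CH2O)n, −78 °C to rt
Reagents that add atoms: formaldehyde (from paraformaldehyde), C=O
Why: Bromine–lithium exchange gives the vinyllithium, whose 1,2-addition to formaldehyde installs C16 with its oxygen; the acetal oxygen is too remote for β-elimination.

Step 7
Reactants: 11 2-methylidene-4-(tetrahydro-2H-pyran-2-yloxy)butan-1-ol
Product: 12 tert-butyl{[2-methylidene-4-(tetrahydro-2H-pyran-2-yloxy)butyl]oxy}diphenylsilane
Conditions: TBDPSCl, imidazole, CH2Cl2, rt
Reagents that add atoms: tert-butylchlorodiphenylsilane, CC(C)(C)[Si](Cl)(c1ccccc1)c1ccccc1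
Why: Silyl ether formation; the bulky TBDPS group is chosen because it survives the acetal methanolysis and resists oxygen-to-carbon silyl migration in the later alkyllithium.

Step 8
Reactants: 12 tert-butyl{[2-methylidene-4-(tetrahydro-2H-pyran-2-yloxy)butyl]oxy}diphenylsilane
Product: 13 4-[(tert-butyldiphenylsilyl)oxy]-3-methylidenebutan-1-ol
Conditions: pyridinium p-toluenesulfonate (cat.), MeOH, 45 °C
Reagents that add atoms: none
Why: Acid-catalysed transacetalisation to methanol removes the tetrahydropyranyl group while the allylic TBDPS ether stays in place.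

Step 9
Reactants: 13 4-[(tert-butyldiphenylsilyl)oxy]-3-methylidenebutan-1-ol
Product: 14 tert-butyl[(4-iodo-2-methylidenebutyl)oxy]diphenylsilane (fragment 2)
Conditions: I2, PPh3, imidazole, CH2Cl2, 0 °C to rt
Reagents that add atoms: iodine, II
Why: Appel-type iodination of the primary alcohol through its alkoxyphosphonium salt, buffered by imidazole so that the silyl ether and the 1,1-disubstituted alkene are not touched.

Step 10
Reactants: 14 tert-butyl[(4-iodo-2-methylidenebutyl)oxy]diphenylsilane (fragment 2); 7 saturated hydroxy ketone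
Product: 17 (5R,6R,8R,9R,10S)-16-[(tert-butyldiphenylsilyl)oxy]-15-nor-5β-labd-13-ene-6,9-diol (6β-OH; 9α-OH; C11 β), via alkyllithium 15 (not isolated), via organocerium dichloride 16 (not isolated)
Conditions: 14 (3 equiv), t-BuLi (6 equiv), Et2O, −78 °C; CeCl3 (3 equiv), THF, −78 °C; then 7, −78 to −20 °C; aq. NH4Cl
Reagents that add atoms: none
Why: Organocerium 1,2-addition to a hindered ketone: one equivalent of the weakly basic reagent turns the C6 hydroxyl into its alkoxide without enolising towards C8, and the next attacks C9 from the β face, past the C10 methyl and H8 and not past C1 and the α C8 methyl, so that the new hydroxyl is α and C11 is β.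

Step 11
Reactants: 17 (5R,6R,8R,9R,10S)-16-[(tert-butyldiphenylsilyl)oxy]-15-nor-5β-labd-13-ene-6,9-diol
Product: 18 (5R,6R,8R,9R,10S)-15-nor-5β-labd-13-ene-6,9,16-triol
Conditions: Bu4NF, THF, rt
Reagents that add atoms: none
Why: Fluoride-induced silyl ether cleavage frees the primary allylic hydroxyl that has to anchor the epoxidation catalyst.

Step 12
Reactants: 18 (5R,6R,8R,9R,10S)-15-nor-5β-labd-13-ene-6,9,16-triol
Product: 19 (13R)-13,14-epoxy-15-nor-5β-labdane-6β,9α,16-triol
Conditions: Ti(OiPr)4 (30 mol %), D-(−)-diethyl tartrate (36 mol %), t-BuOOH, 4 Å MS, CH2Cl2, −20 °C; non-acidic work-up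
Reagents that add atoms: tert-butyl hydroperoxide, CC(C)(C)OO
Why: Titanium–tartrate (Sharpless) asymmetric epoxidation of a 2-substituted allylic alcohol: the primary allylic hydroxyl binds titanium and the tartrate ligand alone decides the face of C13=C14, far from the ring stereocentres, which sets C13 under reagent control.

Step 13
Reactants: 19 (13R)-13,14-epoxy-15-nor-5β-labdane-6β,9α,16-triol
Product: 20 (13S)-16-[(tert-butyldimethylsilyl)oxy]-13,14-epoxy-15-nor-5β-labdane-6β,9α-diol (same spatial arrangement at C13 as in 19)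
Conditions: TBSCl, imidazole, DMF, 0 °C
Reagents that add atoms: tert-butylchlorodimethylsilane, CC(C)(C)[Si](C)(C)Cl
Why: Selective silylation of the primary hydroxyl over the hindered secondary C6 and tertiary C9 hydroxyls tags C16 before ring closure, so that the two oxygenated one-carbon arms on C13 stay distinguishable.

Step 14
Reactants: 20 (13S)-16-[(tert-butyldimethylsilyl)oxy]-13,14-epoxy-15-nor-5β-labdane-6β,9α-diol
Product: 21 (13R)-16-[(tert-butyldimethylsilyl)oxy]-9α,13-epoxy-15-nor-5β-labdane-6β,14-diol (9,13-spiro-tetrahydrofuran)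
Conditions: camphor-10-sulfonic acid (10 mol %), CH2Cl2, 0 °C
Reagents that add atoms: none
Why: Acid-catalysed 5-exo epoxide opening: the C9 hydroxyl attacks the tertiary, better cation-stabilising C13 with inversion, which fixes the spiro C13 configuration set up in step 12 and leaves C14 as the only primary hydroxyl.

Step 15
Reactants: 21 (13R)-16-[(tert-butyldimethylsilyl)oxy]-9α,13-epoxy-15-nor-5β-labdane-6β,14-diol
Product: 22 (13S)-16-[(tert-butyldimethylsilyl)oxy]-6β-hydroxy-9α,13-epoxy-15-nor-5β-labdan-14-al
Conditions: 2,2,6,6-tetramethylpiperidin-1-oxyl (10 mol %), PhI(OAc)2, CH2Cl2, rt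
Reagents that add atoms: none
Why: Oxoammonium-mediated oxidation, selective for primary over secondary alcohols, turns C14 into the aldehyde and leaves the C6 hydroxyl alone; the aldehyde has no α-hydrogen and cannot epimerise.

Step 16
Reactants: 22 (13S)-16-[(tert-butyldimethylsilyl)oxy]-6β-hydroxy-9α,13-epoxy-15-nor-5β-labdan-14-al
Product: 23 (13R)-16-[(tert-butyldimethylsilyl)oxy]-9α,13-epoxy-5β-labd-14-yn-6β-ol
Conditions: dimethyl (1-diazo-2-oxopropyl)phosphonate, K2CO3, MeOH, 0 °C to rt
Reagents that add atoms: dimethyl (1-diazo-2-oxopropyl)phosphonate, CC(=O)C(=[N+]=[N-])P(=O)(OC)OC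
Why: Ohira–Bestmann alkynylation (Seyferth–Gilbert homologation): the diazomethylphosphonate anion formed in the flask converts the aldehyde into the terminal alkyne under mild carbonate conditions and so adds C15.

Step 17
Reactants: 23 (13R)-16-[(tert-butyldimethylsilyl)oxy]-9α,13-epoxy-5β-labd-14-yn-6β-ol
Product: 24 (13R)-9α,13-epoxy-5β-labd-14-yne-6β,16-diol
Conditions: Bu4NF, THF, 0 °C to rt
Reagents that add atoms: none
Why: Fluoride-induced cleavage of the TBS ether liberates the homopropargylic C16 hydroxyl needed for ring closure.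

Step 18
Reactants: 24 (13R)-9α,13-epoxy-5β-labd-14-yne-6β,16-diol
Product: 25 (13R)-9α,13:15,16-diepoxy-5β-labd-14-en-6β-ol (bis-spiro dihydrofuran)
Conditions: Mo(CO)6 (30 mol %), Me3NO (30 mol %), Et3N, Et2O, rt
Reagents that add atoms: none
Why: Endo-selective alkynol cycloisomerisation: the amine-ligated molybdenum pentacarbonyl converts the terminal alkyne into a metal vinylidene whose electrophilic carbon (C15) is attacked by the C16 hydroxyl, closing the 2,3-dihydrofuran under basic conditions that the acid-labile spiro enol ether tolerates; no stereocentre is formed.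

Step 19
Reactants: 25 (13R)-9α,13:15,16-diepoxy-5β-labd-14-en-6β-ol
Product: 26 (5R,6R,8R,9R,10S,13R)-6-acetoxy-9,13:15,16-diepoxy-5β-labd-14-ene (CNP0242014.2)
Conditions: Ac2O, 4-(dimethylamino)pyridine (cat.), pyridine, rt
Reagents that add atoms: acetic anhydride, CC(=O)OC(C)=O
Why: Nucleophile-catalysed acetylation of the last free hydroxyl under purely basic conditions, because acid would expel the C13 oxygen from the 3-alkoxy-2,3-dihydrofuran and aromatise it to a furan; the C6 configuration is untouched.

Compound list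
1 | 2,6-dimethyl-1,4-benzoquinone | CC1=CC(=O)C=C(C)C1=O | starting material
2 | 4-methylpenta-1,3-diene | CC(C)=CC=C | starting material
3 | (4aR,8aS)-2,5,5,8a-tetramethyl-4a,5,8,8a-tetrahydronaphthalene-1,4-dione (cis-fused ene-dione) | O=C1C=C(C)C(=O)[C@@]2(C)CC=CC(C)(C)[C@@H]12 | intermediate
4 | (4S,4aR,8aS)-4-hydroxy-2,5,5,8a-tetramethyl-4a,5,8,8a-tetrahydronaphthalen-1(4H)-one (6α-hydroxy enone) | O[C@H]1C=C(C)C(=O)[C@@]2(C)CC=CC(C)(C)[C@@H]12 | intermediate
5 | 4-nitrobenzoate ester of 6 (6β-ester, C6 inverted) | O=C(O[C@@H]1C=C(C)C(=O)[C@@]2(C)CC=CC(C)(C)[C@@H]12)c1ccc(cc1)[N+](=O)[O-] | intermediate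
6 | (4R,4aR,8aS)-4-hydroxy-2,5,5,8a-tetramethyl-4a,5,8,8a-tetrahydronaphthalen-1(4H)-one (6β-hydroxy enone) | O[C@@H]1C=C(C)C(=O)[C@@]2(C)CC=CC(C)(C)[C@@H]12 | intermediate
7 | (2R,4R,4aR,8aS)-4-hydroxy-2,5,5,8a-tetramethyloctahydronaphthalen-1(2H)-one (6β-hydroxy-8α-methyl-cis-decalin-9-one) | O[C@@H]1C[C@@H](C)C(=O)[C@@]2(C)CCCC(C)(C)[C@@H]12 | intermediate
8 | 3-bromobut-3-en-1-ol | OCCC(Br)=C | starting material
9 | 2-[(3-bromobut-3-en-1-yl)oxy]tetrahydro-2H-pyran (racemic acetal) | C=C(Br)CCOC1CCCCO1 | intermediate
10 | [1-methylidene-3-(tetrahydro-2H-pyran-2-yloxy)propyl]lithium (vinyllithium) | [Li]C(=C)CCOC1CCCCO1 | intermediate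
11 | 2-methylidene-4-(tetrahydro-2H-pyran-2-yloxy)butan-1-ol | OCC(=C)CCOC1CCCCO1 | intermediate
12 | tert-butyl{[2-methylidene-4-(tetrahydro-2H-pyran-2-yloxy)butyl]oxy}diphenylsilane | C=C(CCOC1CCCCO1)CO[Si](c1ccccc1)(c1ccccc1)C(C)(C)C | intermediate
13 | 4-[(tert-butyldiphenylsilyl)oxy]-3-methylidenebutan-1-ol | OCCC(=C)CO[Si](c1ccccc1)(c1ccccc1)C(C)(C)C | intermediate
14 | tert-butyl[(4-iodo-2-methylidenebutyl)oxy]diphenylsilane (fragment 2) | ICCC(=C)CO[Si](c1ccccc1)(c1ccccc1)C(C)(C)C | intermediate
15 | {4-[(tert-butyldiphenylsilyl)oxy]-3-methylidenebutyl}lithium (alkyllithium) | [Li]CCC(=C)CO[Si](c1ccccc1)(c1ccccc1)C(C)(C)C | intermediate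
16 | dichloro{4-[(tert-butyldiphenylsilyl)oxy]-3-methylidenebutyl}cerium (organocerium dichloride) | Cl[Ce](Cl)CCC(=C)CO[Si](c1ccccc1)(c1ccccc1)C(C)(C)C | intermediate
17 | (5R,6R,8R,9R,10S)-16-[(tert-butyldiphenylsilyl)oxy]-15-nor-5β-labd-13-ene-6,9-diol (6β-OH, 9α-OH, 8α-methyl, exocyclic C13=C14) | O[C@@H]1C[C@@H](C)[C@](O)(CCC(=C)CO[Si](c3ccccc3)(c3ccccc3)C(C)(C)C)[C@@]2(C)CCCC(C)(C)[C@@H]12 | intermediate
18 | (5R,6R,8R,9R,10S)-15-nor-5β-labd-13-ene-6,9,16-triol | O[C@@H]1C[C@@H](C)[C@](O)(CCC(=C)CO)[C@@]2(C)CCCC(C)(C)[C@@H]12 | intermediate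
19 | (13R)-13,14-epoxy-15-nor-5β-labdane-6β,9α,16-triol | O[C@@H]1C[C@@H](C)[C@](O)(CC[C@@]3(CO)CO3)[C@@]2(C)CCCC(C)(C)[C@@H]12 | intermediate
20 | (13S)-16-[(tert-butyldimethylsilyl)oxy]-13,14-epoxy-15-nor-5β-labdane-6β,9α-diol | O[C@@H]1C[C@@H](C)[C@](O)(CC[C@@]3(CO[Si](C)(C)C(C)(C)C)CO3)[C@@]2(C)CCCC(C)(C)[C@@H]12 | intermediate
21 | (13R)-16-[(tert-butyldimethylsilyl)oxy]-9α,13-epoxy-15-nor-5β-labdane-6β,14-diol | O[C@@H]1C[C@@H](C)[C@]2(CC[C@](CO[Si](C)(C)C(C)(C)C)(CO)O2)[C@@]2(C)CCCC(C)(C)[C@@H]12 | intermediate
22 | (13S)-16-[(tert-butyldimethylsilyl)oxy]-6β-hydroxy-9α,13-epoxy-15-nor-5β-labdan-14-al | O[C@@H]1C[C@@H](C)[C@]2(CC[C@](CO[Si](C)(C)C(C)(C)C)(C=O)O2)[C@@]2(C)CCCC(C)(C)[C@@H]12 | intermediate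
23 | (13R)-16-[(tert-butyldimethylsilyl)oxy]-9α,13-epoxy-5β-labd-14-yn-6β-ol | O[C@@H]1C[C@@H](C)[C@]2(CC[C@](CO[Si](C)(C)C(C)(C)C)(C#C)O2)[C@@]2(C)CCCC(C)(C)[C@@H]12 | intermediate
24 | (13R)-9α,13-epoxy-5β-labd-14-yne-6β,16-diol | O[C@@H]1C[C@@H](C)[C@]2(CC[C@](CO)(C#C)O2)[C@@]2(C)CCCC(C)(C)[C@@H]12 | intermediate
25 | (13R)-9α,13:15,16-diepoxy-5β-labd-14-en-6β-ol | O[C@@H]1C[C@@H](C)[C@]2(CC[C@]3(C=COC3)O2)[C@@]2(C)CCCC(C)(C)[C@@H]12 | intermediate
26 | (5R,6R,8R,9R,10S,13R)-6-acetoxy-9,13:15,16-diepoxy-5β-labd-14-ene (CNP0242014.2) | CC(=O)O[C@@H]1C[C@@H](C)[C@]2(CC[C@]3(C=COC3)O2)[C@@]2(C)CCCC(C)(C)[C@@H]12 | target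

Total step count: 19.
Longest linear sequence: 15 steps (steps 5 to 9, then 10 to 19, from 3-bromobut-3-en-1-ol); the decalin branch runs 14 steps (steps 1 to 4, then 10 to 19).

Steps most likely to fail

First, step 1. The Z-methyl of diene 2 may keep it out of the s-cis conformer, so that ring formation is outrun by acid-induced oligomerisation or isomerisation of the diene. The fallback sets out from quinone 1 and uses, under the same oxazaborolidinium catalysis, the much more nucleophilic silyl dienol ether of mesityl oxide, 2-(tert-butyldimethylsilyloxy)-4-methylpenta-1,3-diene F1 (mesityl oxide, LiN(iPr)2, TBSCl). Such 2-silyloxydienes are standard partners of quinones with this catalyst and can also close ring A stepwise by a Mukaiyama–Michael addition at C10 followed by Michael closure at C5, with the same regiochemistry. The resulting cis-fused silyl enol ether adduct F2 is converted with CsF and PhNTf2 into the C2 enol triflate F3. Palladium-catalysed formate reduction (Pd(OAc)2, PPh3, Bu3N, HCO2H, DMF) then removes the oxygen and leaves the C2=C3 alkene, which brings the route back at 3.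

Second, step 3. Displacement at the hindered allylic C6 may lose out to elimination towards a dienone or stop at incomplete inversion under the redox-condensation conditions. The fallback sets out from 4 and separates activation from displacement. MsCl and Et3N give the 6α-mesylate F4. The weakly basic carboxylate of CsOAc with 18-crown-6 in toluene then displaces it from the open β face to give the 6β-acetate F5. Cold K2CO3 in MeOH returns the route at 6.

Third, step 10. The doubly flanked C9 ketone may be enolised (with loss of the C8 configuration) or may not be reached at all by the bulky functionalised reagent, which can also decay before it adds. The fallback sets out from 7 and brings in the side chain in two stages. The small vinyl nucleophile (CH2=CHMgBr, CeCl3, THF) adds from the same β face to give the 9-vinyl diol F6. Hydroboration with 9-BBN-H gives the B-alkyl-9-BBN adduct F7. Suzuki–Miyaura coupling of F7 with 2-bromoallyl tert-butyldiphenylsilyl ether F8 (from 2-bromoprop-2-en-1-ol, TBDPSCl, imidazole) under Pd(dppf)Cl2, AsPh3 and Cs2CO3 in DMF/H2O forms the C12–C13 bond and rejoins the route at 17.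

Further compounds
F1 | step 1 | 2-(tert-butyldimethylsilyloxy)-4-methylpenta-1,3-diene | C=C(O[Si](C)(C)C(C)(C)C)C=C(C)C
F2 | step 1 | cis-fused silyl enol ether adduct (C2 silyloxy, C2=C3; 4aR,8aS as in 3) | O=C1C=C(C)C(=O)[C@@]2(C)CC(O[Si](C)(C)C(C)(C)C)=CC(C)(C)[C@@H]12
F3 | step 1 | C2 enol triflate of the cis-fused ene-dione | O=C1C=C(C)C(=O)[C@@]2(C)CC(OS(=O)(=O)C(F)(F)F)=CC(C)(C)[C@@H]12
F4 | step 3 | 6α-methanesulfonate of 4 | CS(=O)(=O)O[C@H]1C=C(C)C(=O)[C@@]2(C)CC=CC(C)(C)[C@@H]12
F5 | step 3 | 6β-acetate of 6 | CC(=O)O[C@@H]1C=C(C)C(=O)[C@@]2(C)CC=CC(C)(C)[C@@H]12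
F6 | step 10 | 9β-vinyl-6β,9α-diol (C11=C12 vinyl carbinol of the cis-decalin) | O[C@@H]1C[C@@H](C)[C@](O)(C=C)[C@@]2(C)CCCC(C)(C)[C@@H]12
F7 | step 10 | B-alkyl-9-BBN adduct of F6 (boron on C12) | O[C@@H]1C[C@@H](C)[C@](O)(CCB3C4CCCC3CCC4)[C@@]2(C)CCCC(C)(C)[C@@H]12
F8 | step 10 | [(2-bromoprop-2-en-1-yl)oxy](tert-butyl)diphenylsilane | C=C(Br)CO[Si](c1ccccc1)(c1ccccc1)C(C)(C)C
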